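**Retrosynthetic overview**

1. Numbering (13-oxabicyclo[10.2.2]hexadecane): C1 ring CH, C2–C11 tether (C4=C5 E-alkene, C8 methylidene, C9 carbinol), C12 C(CH3)O, O13, C14 C(CH3)2, C15 CH2, C16 CHOAc; target 14 ⇐ acetate 13 ⇐ alcohol 12 (desilylation, acetylation).
2. 12 ⇐ bicyclic enol ether 10 (C12=C16): epoxidation anti to the tether, then syn methyl transfer from AlMe3, sets C16–O and C12–CH3.
3. 10 ⇐ acyclic vinyl ketone 9 by one formal inverse-electron-demand hetero-Diels–Alder addition of the enone O13=C12–C16=C15 across the terminal isopropylidene C1=C14; C15–C1 and O13–C14 form together, so the 14-membered carbocycle and the oxane close in this one step and no ring exists before it.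
4. Enabling feature: the oxane O13–C14–C1–C15–C16–C12 is a 2,2-dimethyloxane, i.e. a prenyl terminus (C1 = CH, C14 = tertiary carbon with two methyls) joined to a four-atom unit C15–C16–C12–O13 that is a vinyl ketone once the C12 methyl and the C16 oxygen are taken off; the C2–C11 tether with the C4 methyl is the chain of geranylacetone.
5. 9 ⇐ Weinreb amide 8 + vinylmagnesium bromide; C9 from CBS reduction of enone 6; 6 ⇐ Shapiro vinyllithium 5 (from geranylacetone 3) + succinic bis-Weinreb amide 2 (from succinyl chloride 1).

Key step: step 7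

Assumption: in step 7 the C9 silyloxy stereocentre is taken to steer the new C1 centre to the relative configuration of the target; should the opposite sense prevail, the same route started with the (R)-CBS catalyst, followed by inversion of C9 at the end, would correct it.

**Route**

Step 1
Reactants: 1 succinyl chloride
Product: 2 N1,N4-dimethoxy-N1,N4-dimethylbutanediamide
Conditions: MeNHOMe·HCl (2.2 equiv), pyridine (4.5 equiv), CH2Cl2, 0 °C → rt
Reagents that add atoms: N,O-dimethylhydroxylamine hydrochloride, CNOC.Cl
Why: Twofold acyl substitution of the acid chloride (Weinreb amide formation) should give the bis-amide; no stereocentre is formed.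

Step 2
Reactants: 3 geranylacetone
Product: 4 (E)-2,4,6-triisopropylbenzenesulfonylhydrazone of geranylacetone
Conditions: 2,4,6-triisopropylbenzenesulfonohydrazide (1.05 equiv), THF, cat. HCl, rt
Reagents that add atoms: 2,4,6-triisopropylbenzenesulfonohydrazide, CC(C)c1cc(C(C)C)c(S(=O)(=O)NN)c(C(C)C)c1
Why: Hydrazone condensation at the only carbonyl should give the E isomer (N–N syn to the methyl group), and the hindered aryl group prevents ortho-lithiation in the next step; no carbon stereocentre is formed.

Step 3
Reactants: 4 (E)-2,4,6-triisopropylbenzenesulfonylhydrazone of geranylacetone; 2 N1,N4-dimethoxy-N1,N4-dimethylbutanediamide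
Product: 6 (8E)-N-methoxy-N,9,13-trimethyl-5-methylidene-4-oxotetradeca-8,12-dienamide, via vinyllithium 5 (not isolated)
Conditions: n-BuLi (2.2 equiv), TMEDA/hexane, −78 → 0 °C; then 2 (1.5 equiv), THF, −78 °C; cold 1 M HCl
Reagents that add atoms: none
Why: Shapiro reaction: the hydrazone dianion forms at the methyl group, loses sulfinate and N2 to give the 2-lithio-1-alkene, which should add only once to the diamide because the chelated tetrahedral adduct survives until the quench (Weinreb ketone synthesis).

Step 4
Reactants: 6 (8E)-N-methoxy-N,9,13-trimethyl-5-methylidene-4-oxotetradeca-8,12-dienamide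
Product: 7 (4R,8E)-4-hydroxy-N-methoxy-N,9,13-trimethyl-5-methylidenetetradeca-8,12-dienamide
Conditions: (S)-1-methyl-3,3-diphenyltetrahydro-1H,3H-pyrrolo[1,2-c][1,3,2]oxazaborole (0.2 equiv), catecholborane (1.8 equiv), toluene, −78 °C; MeOH, then H2O
Reagents that add atoms: none
Why: Corey–Bakshi–Shibata reduction: the α-branched alkenyl group acts as the large substituent, so the (S)-catalyst should deliver hydride to give the (R)-allylic alcohol (C9 of the target), while catecholborane at −78 °C leaves the Weinreb amide and the alkenes untouched.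

Step 5
Reactants: 7 (4R,8E)-4-hydroxy-N-methoxy-N,9,13-trimethyl-5-methylidenetetradeca-8,12-dienamide
Product: 8 (4R,8E)-4-(tert-butyldimethylsilyloxy)-N-methoxy-N,9,13-trimethyl-5-methylidenetetradeca-8,12-dienamide
Conditions: TBSCl, imidazole, DMF, rt
Reagents that add atoms: tert-butyldimethylsilyl chloride, C[Si](C)(Cl)C(C)(C)C
Why: Silylation of the only hydroxyl group protects C9–OH against the Grignard reagent, the Lewis acid and AlMe3 and removes its electron density from the neighbouring methylidene.

Step 6
Reactants: 8 (4R,8E)-4-(tert-butyldimethylsilyloxy)-N-methoxy-N,9,13-trimethyl-5-methylidenetetradeca-8,12-dienamide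
Product: 9 (6R,10E)-6-(tert-butyldimethylsilyloxy)-11,15-dimethyl-7-methylidenehexadeca-1,10,14-trien-3-one
Conditions: CH2=CHMgBr (2 equiv), THF, −78 → 0 °C; cold 1 M HCl
Reagents that add atoms: vinylmagnesium bromide, C=C[Mg]Br
Why: Weinreb ketone synthesis: the chelated adduct collapses to the vinyl ketone only on the acidic quench, which also protonates the liberated amine so that it cannot add to the enone.

Step 7
Reactants: 9 (6R,10E)-6-(tert-butyldimethylsilyloxy)-11,15-dimethyl-7-methylidenehexadeca-1,10,14-trien-3-one
Product: 10 (1R,4E,9R)-9-(tert-butyldimethylsilyloxy)-4,14,14-trimethyl-8-methylidene-13-oxabicyclo[10.2.2]hexadeca-4,12(16)-diene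
Conditions: Me2AlCl (1.1 equiv), CH2Cl2, slow addition of 9 to 2 mM, −78 → −30 °C; Et3N, then aq. NaHCO3
Reagents that add atoms: none
Why: Proposed new method: Me2AlCl complexes the s-cis vinyl ketone, the isopropylidene CH (C1) attacks the enone terminus C15 while the aluminium enolate oxygen O13 closes on the developing tertiary cation at C14 (asynchronous [4+2], at most a short-lived zwitterion; an ene-type isopropenyl ketone, if formed, re-enters the same cation and ends in the same enol ether). The closest known reaction types are the Lewis acid-promoted addition of alkyl vinyl ketones to trisubstituted alkenes that gives 3,4-dihydro-2H-pyrans, intramolecular oxadiene hetero-Diels–Alder reactions onto isopropylidene groups, and the cationic 14-membered ring closure of geranylgeranyl-type chains at the isopropylidene terminus by a conjugated acylium ion; new here is a simple vinyl ketone closing a 14-membered ring. The carbocycle closes in a 14-membered mode that is endo at the vinyl ketone and exo at the isopropylidene (C14 stays outside the carbocycle), and the oxane closes as the six-membered [4+2] ring through O13–C14 bonding. C1 is the only new stereocentre: the alkene face is chosen by the fold of the ten-carbon tether, and the fold that keeps the bulky C9 silyloxy group on the outer face, on the side of the new O13–C14 bridge, should lead from (9R) to (1R) (see assumption). The step needs site selectivity for the terminal alkene, secured because C4=C5 could only close a strained 10-membered ring and the C8 methylidene is deactivated by the allylic silyloxy group and could only close an 8-membered ring by conjugate attack; it also needs a monomeric enone, secured by high dilution and a proton-scavenging methylaluminium Lewis acid.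

Step 8
Reactants: 10 (1R,4E,9R)-9-(tert-butyldimethylsilyloxy)-4,14,14-trimethyl-8-methylidene-13-oxabicyclo[10.2.2]hexadeca-4,12(16)-diene
Product: 12 (1R,4E,9R,12S,16R)-9-(tert-butyldimethylsilyloxy)-4,12,14,14-tetramethyl-8-methylidene-13-oxabicyclo[10.2.2]hexadec-4-en-16-ol, via epoxide 11 (not isolated)
Conditions: dimethyldioxirane (1.05 equiv), acetone/CH2Cl2, −78 °C; volatiles removed cold; AlMe3 (3 equiv), CH2Cl2, −78 → 0 °C; aq. Rochelle salt
Reagents that add atoms: dimethyldioxirane, CC1(C)OO1; trimethylaluminium, C[Al](C)C
Why: Dimethyldioxirane should epoxidise the electron-rich enol ether far faster than the isolated alkenes and on the face anti to the tether (sets C16), and AlMe3 then opens the 1,2-anhydro ketal to the cyclic oxocarbenium ion and transfers methyl to C12 from the aluminate on the same face (glycal epoxide C-glycosylation), the only face that keeps C11 cis to C2 (sets C12).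

Step 9
Reactants: 12 (1R,4E,9R,12S,16R)-9-(tert-butyldimethylsilyloxy)-4,12,14,14-tetramethyl-8-methylidene-13-oxabicyclo[10.2.2]hexadec-4-en-16-ol
Product: 13 (1R,4E,9R,12S,16R)-9-(tert-butyldimethylsilyloxy)-4,12,14,14-tetramethyl-8-methylidene-13-oxabicyclo[10.2.2]hexadec-4-en-16-yl acetate
Conditions: Ac2O, Et3N, DMAP (cat.), CH2Cl2, rt
Reagents that add atoms: acetic anhydride, CC(=O)OC(C)=O
Why: DMAP-catalysed acylation of the only free hydroxyl group (the hindered C16 alcohol) should give the acetate without touching any stereocentre.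

Step 10
Reactants: 13 (1R,4E,9R,12S,16R)-9-(tert-butyldimethylsilyloxy)-4,12,14,14-tetramethyl-8-methylidene-13-oxabicyclo[10.2.2]hexadec-4-en-16-yl acetate
Product: 14 (1R,4E,9R,12S,16R)-9-hydroxy-4,12,14,14-tetramethyl-8-methylidene-13-oxabicyclo[10.2.2]hexadec-4-en-16-yl acetate
Conditions: HF·pyridine, pyridine/THF, 0 °C → rt
Reagents that add atoms: none
Why: Fluoride-mediated silyl ether cleavage under buffered, non-basic conditions should free the C9 allylic alcohol while the acetate, the di-tertiary ether and the alkenes stay intact.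

**Compound list**

1 | succinyl chloride (butanedioyl dichloride) | O=C(Cl)CCC(=O)Cl | starting material
2 | N1,N4-dimethoxy-N1,N4-dimethylbutanediamide (succinic bis-Weinreb amide) | CON(C)C(=O)CCC(=O)N(C)OC | intermediate
3 | geranylacetone, (5E)-6,10-dimethylundeca-5,9-dien-2-one (E isomer) | CC(=O)CC/C=C(\C)CCC=C(C)C | starting material
4 | (E)-N'-[(5E)-6,10-dimethylundeca-5,9-dien-2-ylidene]-2,4,6-triisopropylbenzenesulfonohydrazide | C/C(=N\NS(=O)(=O)c1c(C(C)C)cc(C(C)C)cc1C(C)C)CC/C=C(\C)CCC=C(C)C | intermediate
5 | (5E)-6,10-dimethylundeca-1,5,9-trien-2-yllithium (vinyllithium, not isolated) | [Li]C(=C)CC/C=C(\C)CCC=C(C)C | intermediate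
6 | (8E)-N-methoxy-N,9,13-trimethyl-5-methylidene-4-oxotetradeca-8,12-dienamide | CON(C)C(=O)CCC(=O)C(=C)CC/C=C(\C)CCC=C(C)C | intermediate
7 | (4R,8E)-4-hydroxy-N-methoxy-N,9,13-trimethyl-5-methylidenetetradeca-8,12-dienamide | CON(C)C(=O)CC[C@@H](O)C(=C)CC/C=C(\C)CCC=C(C)C | intermediate
8 | (4R,8E)-4-(tert-butyldimethylsilyloxy)-N-methoxy-N,9,13-trimethyl-5-methylidenetetradeca-8,12-dienamide | CON(C)C(=O)CC[C@@H](O[Si](C)(C)C(C)(C)C)C(=C)CC/C=C(\C)CCC=C(C)C | intermediate
9 | (6R,10E)-6-(tert-butyldimethylsilyloxy)-11,15-dimethyl-7-methylidenehexadeca-1,10,14-trien-3-one | C=CC(=O)CC[C@@H](O[Si](C)(C)C(C)(C)C)C(=C)CC/C=C(\C)CCC=C(C)C | intermediate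
10 | (1R,4E,9R)-9-(tert-butyldimethylsilyloxy)-4,14,14-trimethyl-8-methylidene-13-oxabicyclo[10.2.2]hexadeca-4,12(16)-diene | C=C1CC/C=C(\C)CC[C@@H]2CC=C(CC[C@H]1O[Si](C)(C)C(C)(C)C)OC2(C)C | intermediate
11 | (1R,4E,9R,12S,16R)-12,16-epoxide of 10, oxygen on the face anti to the tether (not isolated) | C=C1CC/C=C(\C)CC[C@@H]2C[C@H]3O[C@@]3(CC[C@H]1O[Si](C)(C)C(C)(C)C)OC2(C)C | intermediate
12 | (1R,4E,9R,12S,16R)-9-(tert-butyldimethylsilyloxy)-4,12,14,14-tetramethyl-8-methylidene-13-oxabicyclo[10.2.2]hexadec-4-en-16-ol | C=C1CC/C=C(\C)CC[C@@H]2C[C@@H](O)[C@](C)(CC[C@H]1O[Si](C)(C)C(C)(C)C)OC2(C)C | intermediate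
13 | (1R,4E,9R,12S,16R)-9-(tert-butyldimethylsilyloxy)-4,12,14,14-tetramethyl-8-methylidene-13-oxabicyclo[10.2.2]hexadec-4-en-16-yl acetate | C=C1CC/C=C(\C)CC[C@@H]2C[C@@H](OC(C)=O)[C@](C)(CC[C@H]1O[Si](C)(C)C(C)(C)C)OC2(C)C | intermediate
14 | (1R,4E,9R,12S,16R)-9-hydroxy-4,12,14,14-tetramethyl-8-methylidene-13-oxabicyclo[10.2.2]hexadec-4-en-16-yl acetate (CNP0202897.1) | C=C1CC/C=C(\C)CC[C@@H]2C[C@@H](OC(C)=O)[C@](C)(CC[C@H]1O)OC2(C)C | target

**Step count and risks**

Total step count: 10. Longest linear sequence: 9 steps (3 → 14, steps 2–10).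

Steps most likely to fail:

1. Step 7 (Proposed new method). The complexed vinyl ketone may oligomerise, or the C8 methylidene may add to the complexed carbonyl in a six-membered Prins closure, faster than the chain folds into the 14-membered transition state. The fold may also show poor facial selectivity at C1. The fallback uses known chemistry, sets out from 8 and returns at 10. HOBr addition (NBS, THF/H2O, 0 °C) at the terminal, most accessible trisubstituted alkene should give bromohydrin F1, with bromine on the future C1 and the hydroxyl on the future C14. Silylation of the tertiary alcohol (TMSOTf, 2,6-lutidine) gives bromo silyl ether F2, and vinylmagnesium bromide converts the Weinreb amide into bromo vinyl ketone F3. Bu3SnH/AIBN in dilute benzene at 80 °C (syringe pump) should close the 14-membered ring by endo addition of the secondary radical to the vinyl ketone terminus, a tin hydride radical macrocyclisation onto an enone, to give macrocyclic ketone F4. Camphorsulfonic acid in warm benzene then cleaves the trimethylsilyl ether and dehydrates the hydroxy ketone through its hemiketal to enol ether 10. In this variant the ring oxygen comes from water and the two bonds are made in separate steps.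

2. Step 8. The epoxidation may lose chemoselectivity (oxidation of the C4=C5 alkene), or the labile epoxide may rearrange by hydride shift before the methyl group is transferred. The fallback sets out from 10 and returns at 12. Epoxidation with dimethyldioxirane followed by methanol at −78 → 0 °C should open the epoxide to the stable methyl ketal F5. AlMe3 (CH2Cl2, −40 → 0 °C) then replaces the methoxy group through the cyclic oxocarbenium ion with alkoxide-directed methyl delivery (ketal substitution by an organoaluminium reagent), which gives 12.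

3. Step 3. Dianion formation may be incomplete or not regioselective, and the vinyllithium may add twice to the diamide. The fallback sets out from 3 and 2 and returns at 6. Kinetic enolisation of 3 (KN(SiMe3)2, PhNTf2, THF, −78 °C) should give enol triflate F6, and half-reduction of 2 (i-Bu2AlH, 1 equiv, −78 °C) gives aldehyde F7. Nozaki–Hiyama–Kishi coupling (CrCl2, catalytic NiCl2, DMF) joins them to racemic allylic alcohol F8, and Dess–Martin oxidation gives enone 6.

Further compounds

F1 | step 7 | (4R,8E)-12-bromo-4-(tert-butyldimethylsilyloxy)-13-hydroxy-N-methoxy-N,9,13-trimethyl-5-methylidenetetradec-8-enamide (both C12 epimers) | CON(C)C(=O)CC[C@@H](O[Si](C)(C)C(C)(C)C)C(=C)CC/C=C(\C)CCC(Br)C(C)(C)O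
F2 | step 7 | 13-O-trimethylsilyl ether of F1 (both C12 epimers) | CON(C)C(=O)CC[C@@H](O[Si](C)(C)C(C)(C)C)C(=C)CC/C=C(\C)CCC(Br)C(C)(C)O[Si](C)(C)C
F3 | step 7 | (6R,10E)-14-bromo-6-(tert-butyldimethylsilyloxy)-11,15-dimethyl-7-methylidene-15-(trimethylsilyloxy)hexadeca-1,10-dien-3-one (both C14 epimers) | C=CC(=O)CC[C@@H](O[Si](C)(C)C(C)(C)C)C(=C)CC/C=C(\C)CCC(Br)C(C)(C)O[Si](C)(C)C
F4 | step 7 | 14-membered ketone (target numbering): C12 ketone, C15–C1 bond formed, (1R)-C1 bearing 2-(trimethylsilyloxy)propan-2-yl, (9R)-OTBS, C8 methylidene, (4E)-alkene | C=C1CC/C=C(\C)CC[C@@H](C(C)(C)O[Si](C)(C)C)CCC(=O)CC[C@H]1O[Si](C)(C)C(C)(C)C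
F5 | step 8 | (1R,4E,9R,12S,16R)-9-(tert-butyldimethylsilyloxy)-12-methoxy-4,14,14-trimethyl-8-methylidene-13-oxabicyclo[10.2.2]hexadec-4-en-16-ol | C=C1CC/C=C(\C)CC[C@@H]2C[C@@H](O)[C@](OC)(CC[C@H]1O[Si](C)(C)C(C)(C)C)OC2(C)C
F6 | step 3 | (5E)-6,10-dimethylundeca-1,5,9-trien-2-yl trifluoromethanesulfonate | C=C(OS(=O)(=O)C(F)(F)F)CC/C=C(\C)CCC=C(C)C
F7 | step 3 | N-methoxy-N-methyl-4-oxobutanamide | CON(C)C(=O)CCC=O
F8 | step 3 | racemic (8E)-4-hydroxy-N-methoxy-N,9,13-trimethyl-5-methylidenetetradeca-8,12-dienamide | CON(C)C(=O)CCC(O)C(=C)CC/C=C(\C)CCC=C(C)C
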